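**Retrosynthetic overview**
1. Key step (last): both quinone C–O bonds of 24 are formed from water on the 1,4-dimethoxynaphthalene 23 (Ce(IV)). The aryl ether form allows the Mg(0)/Grignard chemistry that a quinone would not survive.
2. C12–C13 (Cu-catalysed Grignard/allylic acetate coupling, then removal of an auxiliary sulfone at C25) divides 23 into lower half 12 and upper half 20.
3. 12 comes from chloromethyl arene 4 (from menadione) and alkyne 10 by carboalumination/Ni coupling (C1–C2, 2E). 10 comes from geranylacetone by terminal allylic C–H hydroxylation (C–O) and one double asymmetric hydrogenation (C7, C11).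
4. 20 comes from (S)-α-cyclogeranyl phenyl sulfone 15 and 12-bromofarnesyl acetate 18 (C24–C25). 18 is made from farnesyl acetate by the same allylic C–H hydroxylation (C–O).
5. Rings: the naphthalene core is bought intact (menadione). The cyclohexene is the only ring built (step 9, new enantioselective cyclisation, sets the ring stereocentre). The quinone ring is unveiled last (step 15).

Assumption: 5, 13 and 16 are bought as the geometrically pure E (E,E) isomers.

**Step 1**
Reactants: 1 menadione (2-methylnaphthalene-1,4-dione)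
Product: 3 1,4-dimethoxy-2-methylnaphthalene, via menadiol 2 (not isolated)
Conditions: Na2S2O4, H2O/THF, rt; then aq NaOH, Me2SO4, Bu4NBr (cat.), N2, rt
Reagents that add atoms: dimethyl sulfate, COS(=O)(=O)OC
Why: Dithionite reduction of the quinone to the hydroquinone followed by phase-transfer Williamson O-methylation in one pot gives the robust dimethyl ether.

**Step 2**
Reactants: 3 1,4-dimethoxy-2-methylnaphthalene
Product: 4 2-(chloromethyl)-1,4-dimethoxy-3-methylnaphthalene
Conditions: (CH2O)n, conc. HCl, AcOH, 50 °C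
Reagents that add atoms: formaldehyde (as paraformaldehyde), C=O; hydrogen chloride, Cl
Why: Blanc chloromethylation attacks the only free position (C3) of the electron-rich dimethoxy ring.

**Step 3**
Reactants: 5 (E)-geranylacetone
Product: 6 (5E,9E)-11-hydroxy-6,10-dimethylundeca-5,9-dien-2-one
Conditions: SeO2 (10 mol%), t-BuOOH (2.5 equiv), salicylic acid (10 mol%), CH2Cl2, 0 °C → rt, stopped at ~70% conversion
Reagents that add atoms: tert-butyl hydroperoxide (terminal oxidant, O transferred via catalytic SeO2), CC(C)(C)OO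
Why: Catalytic SeO2 allylic hydroxylation (ene reaction then [2,3]-shift) is selective for the (E)-methyl of the terminal isopropylidene group, giving the E-allylic alcohol that serves as handle for the later chain union.

**Step 4**
Reactants: 6 (5E,9E)-11-hydroxy-6,10-dimethylundeca-5,9-dien-2-one
Product: 7 (6R,10S)-11-hydroxy-6,10-dimethylundecan-2-one
Conditions: H2 (50 bar), [Ir(cod)(L*)]BArF (1 mol%, L* = chiral bicyclic pyridine–phosphinite N,P ligand), CH2Cl2, rt
Reagents that add atoms: none
Why: Ir–N,P-catalysed asymmetric hydrogenation of trisubstituted olefins (Pfaltz type) reduces both E-olefins, which share the same substituent topology, from the corresponding face, so the ligand antipode that gives the natural isoprenoid series (as for (2E,6E)-farnesol → (3R,7R)-hexahydrofarnesol) sets C6 (R) and C10 (S) in one operation while the ketone is untouched.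

**Step 5**
Reactants: 7 (6R,10S)-11-hydroxy-6,10-dimethylundecan-2-one
Product: 8 (6R,10S)-11-chloro-6,10-dimethylundecan-2-one
Conditions: PPh3, NCS, CH2Cl2, 0 °C → rt
Reagents that add atoms: N-chlorosuccinimide, O=C1CCC(=O)N1Cl
Why: Appel-type chlorination of the primary alcohol proceeds by SN2 at CH2 and leaves both stereocentres and the ketone untouched.

**Step 6**
Reactants: 8 (6R,10S)-11-chloro-6,10-dimethylundecan-2-one
Product: 10 (6R,10S)-11-chloro-6,10-dimethylundec-1-yne, via enol phosphate 9 (not isolated)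
Conditions: LDA (commercial solution, 1.1 equiv), THF, −78 °C; ClP(O)(OEt)2, −78 °C → rt; then LDA (2.3 equiv), −78 → 0 °C; H2O
Reagents that add atoms: none
Why: Negishi methyl ketone → terminal alkyne protocol (kinetic terminal enolate, enol phosphate, LDA elimination) works here because a primary alkyl chloride is inert to LDA at or below 0 °C.

**Step 7**
Reactants: 10 (6R,10S)-11-chloro-6,10-dimethylundec-1-yne; 4 2-(chloromethyl)-1,4-dimethoxy-3-methylnaphthalene
Product: 12 2-[(2E,7R,11S)-12-chloro-3,7,11-trimethyldodec-2-en-1-yl]-1,4-dimethoxy-3-methylnaphthalene, via vinylalane 11 (not isolated)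
Conditions: Me3Al (2 equiv), Cp2ZrCl2 (25 mol%), ClCH2CH2Cl, rt; volatiles removed; then 4, NiCl2(PPh3)2/n-BuLi (3 mol% Ni(0)), THF, rt
Reagents that add atoms: trimethylaluminium, C[Al](C)C
Why: Negishi Zr-catalysed syn-carboalumination gives only the (E)-2-methylalkenylalane, which is cross-coupled with the benzylic chloride under Ni(0) (Lipshutz-type) with retention of geometry, fixing the 2E olefin and the C1–C2 bond while the alkyl chloride and aryl ethers are tolerated.

**Step 8**
Reactants: 13 geranyl bromide
Product: 14 geranyl phenyl sulfone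
Conditions: PhSO2Na, DMF, rt
Reagents that add atoms: sodium benzenesulfinate, [Na+].[O-]S(=O)c1ccccc1
Why: SN2 S-alkylation of the sulfinate by the primary allylic bromide retains the E geometry.

**Step 9**
Reactants: 14 geranyl phenyl sulfone
Product: 15 (S)-α-cyclogeranyl phenyl sulfone
Conditions: chiral confined imidodiphosphorimidate (IDPi) Brønsted acid (5 mol%), (CF3)2CHOH/CH2Cl2 1:3, −40 °C
Reagents that add atoms: none
Why: Proposed new method: a strongly acidic, confined chiral IDPi in a fluorinated alcohol protonates the electron-rich distal C6=C7 olefin (the C2=C3 olefin is deactivated by the allylic sulfonyl group), the chiral anion holds the chain in a chair-like fold so that the C2=C3 π-bond attacks the incipient tertiary cation through one enantiotopic face (C2–C7 ring closure, setting the ring stereocentre as S with the appropriate catalyst antipode), and the resulting tertiary cation/anion pair collapses by kinetic loss of the ring CH2 proton to give the α-olefin rather than the β-isomer; the closest known chemistry is the racemic H2SO4/AcOH cyclisation of geranyl aryl sulfones and IDPi- or Lewis-acid-assisted chiral Brønsted acid polyene cyclisations (homofarnesol to ambroxide type), not yet shown for a sulfonyl-bearing geranyl substrate with olefin-forming termination.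

**Step 10**
Reactants: 16 (2E,6E)-farnesyl acetate
Product: 17 (2E,6E,10E)-12-hydroxy-3,7,11-trimethyldodeca-2,6,10-trien-1-yl acetate
Conditions: SeO2 (10 mol%), t-BuOOH (2.5 equiv), salicylic acid (10 mol%), CH2Cl2, 0 °C → rt, stopped at ~60% conversion
Reagents that add atoms: tert-butyl hydroperoxide (terminal oxidant, O transferred via catalytic SeO2), CC(C)(C)OO
Why: The same SeO2 allylic hydroxylation is selective for the terminal (E)-methyl group because the 2,3-olefin is deactivated by the allylic acetate, giving the 10E allylic alcohol.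

**Step 11**
Reactants: 17 (2E,6E,10E)-12-hydroxy-3,7,11-trimethyldodeca-2,6,10-trien-1-yl acetate
Product: 18 (2E,6E,10E)-12-bromo-3,7,11-trimethyldodeca-2,6,10-trien-1-yl acetate
Conditions: CBr4, PPh3, CH2Cl2, −20 °C
Reagents that add atoms: carbon tetrabromide, BrC(Br)(Br)Br
Why: Appel bromination converts the primary allylic alcohol into the bromide without allylic transposition or loss of E geometry.

**Step 12**
Reactants: 15 (S)-α-cyclogeranyl phenyl sulfone; 18 (2E,6E,10E)-12-bromo-3,7,11-trimethyldodeca-2,6,10-trien-1-yl acetate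
Product: 20 (2E,6E,10E)-3,7,11-trimethyl-13-(phenylsulfonyl)-13-[(1S)-2,6,6-trimethylcyclohex-2-en-1-yl]trideca-2,6,10-trien-1-yl acetate (C13 epimers), via lithiated sulfone 19 (not isolated)
Conditions: n-BuLi (1.05 equiv), THF/DMPU, −78 °C; then 18, −78 → −40 °C
Reagents that add atoms: none
Why: Alkylation of the α-sulfonyl carbanion (Julia/Biellmann-type polyprenoid coupling) is a clean SN2 at the primary allylic bromide that leaves the acetate and the non-acidic ring stereocentre untouched; the new sulfonyl-bearing centre is formed as an inconsequential mixture removed in step 14.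

**Step 13**
Reactants: 12 2-[(2E,7R,11S)-12-chloro-3,7,11-trimethyldodec-2-en-1-yl]-1,4-dimethoxy-3-methylnaphthalene; 20 sulfonyl acetate (C13 epimers)
Product: 22 2-[(2E,7R,11S,14E,18E,22E)-3,7,11,15,19,23-hexamethyl-25-(phenylsulfonyl)-25-[(1S)-2,6,6-trimethylcyclohex-2-en-1-yl]pentacosa-2,14,18,22-tetraen-1-yl]-1,4-dimethoxy-3-methylnaphthalene (C25 epimers), via Grignard reagent 21 (not isolated)
Conditions: Mg (activated), THF, 50 °C; then added to 20, Li2CuCl4 (5 mol%), THF, −78 → 0 °C
Reagents that add atoms: none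
Why: Cu-catalysed Grignard substitution of a primary allylic acetate (Kochi/Schlosser–Fouquet type) occurs at the α-carbon with retention of the 14E geometry and touches no stereocentre.

**Step 14**
Reactants: 22 coupled sulfone (C25 epimers)
Product: 23 2-[(2E,7R,11S,14E,18E,22E)-3,7,11,15,19,23-hexamethyl-25-[(1S)-2,6,6-trimethylcyclohex-2-en-1-yl]pentacosa-2,14,18,22-tetraen-1-yl]-1,4-dimethoxy-3-methylnaphthalene
Conditions: Mg turnings, MeOH/THF, 50 °C
Reagents that add atoms: none
Why: Single-electron reductive desulfonylation of the alkyl aryl sulfone replaces C–S by C–H and merges both C25 epimers, while isolated olefins, aryl ethers and the stereocentres are inert.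

**Step 15**
Reactants: 23 dimethyl ether of the target hydroquinone
Product: 24 target, 2-methyl-3-[(2E,7R,11S,14E,18E,22E)-3,7,11,15,19,23-hexamethyl-25-[(1S)-2,6,6-trimethylcyclohex-2-en-1-yl]pentacosa-2,14,18,22-tetraen-1-yl]naphthalene-1,4-dione
Conditions: (NH4)2Ce(NO3)6 (2.5 equiv), MeCN/CH2Cl2/H2O, 0 °C, 30 min
Reagents that add atoms: water, O
Why: Key step, Ce(IV) oxidative O-demethylation: the p-dimethoxyarene radical cation is attacked at the ipso carbons by water and loses methanol, so both quinone C–O bonds are newly formed, and the isolated trisubstituted olefins and all stereocentres survive at 0 °C.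

**Compound list**
1 | menadione (2-methylnaphthalene-1,4-dione) | CC1=CC(=O)c2ccccc2C1=O | starting material
2 | menadiol (2-methylnaphthalene-1,4-diol) | Cc1cc(O)c2ccccc2c1O | intermediate
3 | 1,4-dimethoxy-2-methylnaphthalene | COc1cc(C)c(OC)c2ccccc12 | intermediate
4 | 2-(chloromethyl)-1,4-dimethoxy-3-methylnaphthalene | COc1c(C)c(CCl)c(OC)c2ccccc12 | intermediate
5 | (E)-geranylacetone, (5E)-6,10-dimethylundeca-5,9-dien-2-one | CC(C)=CCC/C(C)=C/CCC(C)=O | starting material
6 | (5E,9E)-11-hydroxy-6,10-dimethylundeca-5,9-dien-2-one | OC/C(C)=C/CC/C(C)=C/CCC(C)=O | intermediate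
7 | (6R,10S)-11-hydroxy-6,10-dimethylundecan-2-one | OC[C@@H](C)CCC[C@@H](C)CCCC(C)=O | intermediate
8 | (6R,10S)-11-chloro-6,10-dimethylundecan-2-one | ClC[C@@H](C)CCC[C@@H](C)CCCC(C)=O | intermediate
9 | enol phosphate, (6R,10S)-11-chloro-6,10-dimethylundec-1-en-2-yl diethyl phosphate | ClC[C@@H](C)CCC[C@@H](C)CCCC(=C)OP(=O)(OCC)OCC | intermediate
10 | (6R,10S)-11-chloro-6,10-dimethylundec-1-yne | ClC[C@@H](C)CCC[C@@H](C)CCCC#C | intermediate
11 | vinylalane, [(1E,6R,10S)-11-chloro-2,6,10-trimethylundec-1-en-1-yl]dimethylalane | ClC[C@@H](C)CCC[C@@H](C)CCC/C(C)=C/[Al](C)C | intermediate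
12 | 2-[(2E,7R,11S)-12-chloro-3,7,11-trimethyldodec-2-en-1-yl]-1,4-dimethoxy-3-methylnaphthalene | ClC[C@@H](C)CCC[C@@H](C)CCC/C(C)=C/Cc1c(C)c(OC)c2ccccc2c1OC | intermediate
13 | geranyl bromide, (2E)-1-bromo-3,7-dimethylocta-2,6-diene | CC(C)=CCC/C(C)=C/CBr | starting material
14 | geranyl phenyl sulfone, {[(2E)-3,7-dimethylocta-2,6-dien-1-yl]sulfonyl}benzene | CC(C)=CCC/C(C)=C/CS(=O)(=O)c1ccccc1 | intermediate
15 | (S)-α-cyclogeranyl phenyl sulfone, ({[(1S)-2,6,6-trimethylcyclohex-2-en-1-yl]methyl}sulfonyl)benzene | CC1=CCCC(C)(C)[C@@H]1CS(=O)(=O)c1ccccc1 | intermediate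
16 | (2E,6E)-farnesyl acetate | CC(C)=CCC/C(C)=C/CC/C(C)=C/COC(C)=O | starting material
17 | (2E,6E,10E)-12-hydroxy-3,7,11-trimethyldodeca-2,6,10-trien-1-yl acetate | OC/C(C)=C/CC/C(C)=C/CC/C(C)=C/COC(C)=O | intermediate
18 | (2E,6E,10E)-12-bromo-3,7,11-trimethyldodeca-2,6,10-trien-1-yl acetate | BrC/C(C)=C/CC/C(C)=C/CC/C(C)=C/COC(C)=O | intermediate
19 | lithiated sulfone (α-lithio derivative of 15) | CC1=CCCC(C)(C)[C@@H]1C([Li])S(=O)(=O)c1ccccc1 | intermediate
20 | (2E,6E,10E)-3,7,11-trimethyl-13-(phenylsulfonyl)-13-[(1S)-2,6,6-trimethylcyclohex-2-en-1-yl]trideca-2,6,10-trien-1-yl acetate (C13 epimers) | CC1=CCCC(C)(C)[C@@H]1C(S(=O)(=O)c1ccccc1)C/C(C)=C/CC/C(C)=C/CC/C(C)=C/COC(C)=O | intermediate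
21 | Grignard reagent, [(2S,6R,10E)-12-(1,4-dimethoxy-3-methylnaphthalen-2-yl)-2,6,10-trimethyldodec-10-en-1-yl]magnesium chloride | Cl[Mg]C[C@@H](C)CCC[C@@H](C)CCC/C(C)=C/Cc1c(C)c(OC)c2ccccc2c1OC | intermediate
22 | 2-[(2E,7R,11S,14E,18E,22E)-3,7,11,15,19,23-hexamethyl-25-(phenylsulfonyl)-25-[(1S)-2,6,6-trimethylcyclohex-2-en-1-yl]pentacosa-2,14,18,22-tetraen-1-yl]-1,4-dimethoxy-3-methylnaphthalene (C25 epimers) | CC1=CCCC(C)(C)[C@@H]1C(S(=O)(=O)c1ccccc1)C/C(C)=C/CC/C(C)=C/CC/C(C)=C/CC[C@@H](C)CCC[C@@H](C)CCC/C(C)=C/Cc1c(C)c(OC)c2ccccc2c1OC | intermediate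
23 | 2-[(2E,7R,11S,14E,18E,22E)-3,7,11,15,19,23-hexamethyl-25-[(1S)-2,6,6-trimethylcyclohex-2-en-1-yl]pentacosa-2,14,18,22-tetraen-1-yl]-1,4-dimethoxy-3-methylnaphthalene | CC1=CCCC(C)(C)[C@@H]1CC/C(C)=C/CC/C(C)=C/CC/C(C)=C/CC[C@@H](C)CCC[C@@H](C)CCC/C(C)=C/Cc1c(C)c(OC)c2ccccc2c1OC | intermediate
24 | 2-methyl-3-[(2E,7R,11S,14E,18E,22E)-3,7,11,15,19,23-hexamethyl-25-[(1S)-2,6,6-trimethylcyclohex-2-en-1-yl]pentacosa-2,14,18,22-tetraen-1-yl]naphthalene-1,4-dione | CC1=CCCC(C)(C)[C@@H]1CC/C(C)=C/CC/C(C)=C/CC/C(C)=C/CC[C@@H](C)CCC[C@@H](C)CCC/C(C)=C/CC1=C(C)C(=O)c2ccccc2C1=O | target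

**Totals**
Total step count: 15. Longest linear sequence: 8 steps (3, 4, 5, 6, 7, 13, 14, 15, from geranylacetone).

**Steps most likely to fail**

Step 9 (the proposed new cyclisation) may give low enantioselectivity, the β-olefin isomer or incomplete conversion on this deactivated substrate. The fallback uses known chemistry, sets out from 14 and comes back at 15. Conc. H2SO4 in AcOH at 10–15 °C (the established kinetically α-selective cyclisation of geranyl aryl sulfones) gives racemic α-cyclogeranyl phenyl sulfone F1. Preparative chromatography on a chiral stationary phase (SFC, amylose phase) then supplies the (S)-enantiomer, which is 15.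

Step 13 (late Cu-catalysed Grignard/allylic acetate union) may suffer from sluggish Grignard formation from the chloride, attack on the acetate carbonyl, γ-substitution or interference by the sulfone. The fallback sets out from 20 (with 12) and comes back at 23. Mg/MeOH on 20 removes the sulfone and methanolyses the acetate to give the allylic alcohol (2E,6E,10E)-3,7,11-trimethyl-13-[(1S)-2,6,6-trimethylcyclohex-2-en-1-yl]trideca-2,6,10-trien-1-ol F2. PBr3 in Et2O at 0 °C converts it into the allylic bromide (2E,6E,10E)-1-bromo-3,7,11-trimethyl-13-[(1S)-2,6,6-trimethylcyclohex-2-en-1-yl]trideca-2,6,10-triene F3. The Grignard reagent 21 from 12 is then coupled with F3 (Li2CuCl4, THF, −78 °C), the classical sulfone-free and ester-free allylic bromide coupling. This gives 23 directly, so step 14 falls away.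

Step 4 (one catalyst for two different olefin classes) may give insufficient stereopurity at one of the two centres, and the diastereomers are not separable. The fallback sets out from 6 and comes back at 7. The two reductions are separated and optimised independently. First a hydroxyl-directed Ru(OAc)2(BINAP)/H2 hydrogenation in MeOH reduces only the allylic-alcohol olefin and gives (5E,10S)-11-hydroxy-6,10-dimethylundec-5-en-2-one F4. The remaining isolated trialkyl olefin is then hydrogenated with the Ir–N,P catalyst to 7.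

**Further compounds**
F1 | step 9 | racemic α-cyclogeranyl phenyl sulfone, ({[(1RS)-2,6,6-trimethylcyclohex-2-en-1-yl]methyl}sulfonyl)benzene | CC1=CCCC(C)(C)C1CS(=O)(=O)c1ccccc1
F2 | step 13 | (2E,6E,10E)-3,7,11-trimethyl-13-[(1S)-2,6,6-trimethylcyclohex-2-en-1-yl]trideca-2,6,10-trien-1-ol | CC1=CCCC(C)(C)[C@@H]1CC/C(C)=C/CC/C(C)=C/CC/C(C)=C/CO
F3 | step 13 | (2E,6E,10E)-1-bromo-3,7,11-trimethyl-13-[(1S)-2,6,6-trimethylcyclohex-2-en-1-yl]trideca-2,6,10-triene | CC1=CCCC(C)(C)[C@@H]1CC/C(C)=C/CC/C(C)=C/CC/C(C)=C/CBr
F4 | step 4 | (5E,10S)-11-hydroxy-6,10-dimethylundec-5-en-2-one | OC[C@@H](C)CCC/C(C)=C/CCC(C)=O
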